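**Plan**

- The target, 2,3,5-tribromo-6-(2,3,5-tribromo-4-hydroxyphenoxy)benzene-1,4-diol, is achiral, and ring A keeps one hydrogen (C6, ortho to the ether oxygen). The retrosynthesis first cuts the five C–Br bonds that lie ortho to a free hydroxyl, then the O–CH3 bond of a ring A methyl ether.
- Ring B is opened at C4′–C5′ (retro-6π) and re-closed between C2′ and C5′ as a cyclobutenone (retro-4π). The vinyl–carbinol bond and the vinylogous-ester C–O bond are cut last.
- Forward: diisopropyl squarate is taken to semisquaric chloride; ring A enters intact as 2-bromo-4-methoxyphenol; vinylmagnesium bromide adds; ring B then arises by thermal ring expansion; demethylation and fivefold bromination finish.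
- Feature used: ring B (C1′–OAr, C2′–OH, C3′–Br, C4′–Br, C5′–OH, C6′–Br) is a fully substituted 2-aryloxyhydroquinone, the oxygen pattern that a 3-aryloxy-4-hydroxy-4-vinylcyclobutenone gives on heating.
- Stereochemistry: the target has none; the single carbinol stereocentre on the way is racemic and vanishes on aromatization.

Key step: step 6

Remark on the chemistry: the target has six bromines but seven ring positions free of oxygen, so exhaustive bromination of an unbrominated triol would overshoot. 2-Bromo-4-methoxyphenol is therefore taken as the (purchasable) ring A building block; its bromine becomes Br at C2 of ring A, the only bromine not ortho to a free hydroxyl.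

Remark on the chemistry: the aqueous Na2S2O4 wash in step 8 only destroys the slight excess of bromine and returns any trace of quinone to the hydroquinone; it is not part of the stoichiometry of that step.

**Route**

Step 1
Reactants: 1 diisopropyl squarate (3,4-diisopropoxycyclobut-3-ene-1,2-dione)
Product: 3 3-isopropoxycyclobut-3-ene-1,2-dione (isopropyl semisquarate), via 4-hydroxycyclobutenone 2 (not isolated)
Conditions: LiAlH(OtBu)3 (1.05 equiv), THF, −78 → −20 °C; then conc. aq. HCl, CH2Cl2, 0 °C → rt
Reagents that add atoms: none
Why: Hydride 1,2-addition to one squarate carbonyl, then acid-induced 1,3-transposition of the hydroxyl with loss of isopropanol, is the standard reductive entry to alkyl semisquarates.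

Step 2
Reactants: 3 3-isopropoxycyclobut-3-ene-1,2-dione
Product: 4 3-hydroxycyclobut-3-ene-1,2-dione (semisquaric acid)
Conditions: 2 M aq. HCl, 50 °C; evaporate, dry by toluene azeotrope
Reagents that add atoms: water, O
Why: Acid-catalysed vinylogous ester hydrolysis (addition–elimination of water at C3) frees the strong vinylogous acid, and isolating 3 beforehand keeps lithium and aluminium salts away from this water-soluble product.

Step 3
Reactants: 4 3-hydroxycyclobut-3-ene-1,2-dione
Product: 5 3-chlorocyclobut-3-ene-1,2-dione (semisquaric chloride)
Conditions: (COCl)2 (1.1 equiv), DMF (cat.), CH2Cl2, 0 °C → rt; volatiles removed, used crude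
Reagents that add atoms: oxalyl chloride, O=C(Cl)C(=O)Cl
Why: Vilsmeier-type activation converts the vinylogous carboxylic acid into its vinylogous acid chloride, the same reaction type that turns squaric acid into squaric dichloride.

Step 4
Reactants: 5 3-chlorocyclobut-3-ene-1,2-dione; 6 2-bromo-4-methoxyphenol
Product: 7 3-(2-bromo-4-methoxyphenoxy)cyclobut-3-ene-1,2-dione
Conditions: i-Pr2NEt (1.05 equiv), CH2Cl2, −78 → 0 °C; anhydrous filtration through a short silica plug
Reagents that add atoms: none
Why: Addition–elimination of the phenol at the chlorine-bearing carbon (a vinylogous Schotten–Baumann acylation) makes the future diaryl-ether C–O bond as an aryl vinylogous ester, the hindered amine taking up HCl without adding to the dione.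

Step 5
Reactants: 7 3-(2-bromo-4-methoxyphenoxy)cyclobut-3-ene-1,2-dione; 8 vinylmagnesium bromide
Product: 9 3-(2-bromo-4-methoxyphenoxy)-4-ethenyl-4-hydroxycyclobut-2-en-1-one (racemic)
Conditions: CH2=CHMgBr (1.05 equiv), THF, −78 °C; aq. NH4Cl quench at −78 °C; carried on crude
Reagents that add atoms: vinylmagnesium bromide (compound 8), C=C[Mg]Br
Why: Grignard 1,2-addition at low temperature should go to the ketone-like carbonyl next to the aryloxy carbon, since the other carbonyl is deactivated as a vinylogous ester, and the new carbinol centre forms racemic and is erased in step 6.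

Step 6
Reactants: 9 3-(2-bromo-4-methoxyphenoxy)-4-ethenyl-4-hydroxycyclobut-2-en-1-one
Product: 12 2-(2-bromo-4-methoxyphenoxy)benzene-1,4-diol, via dienylketene 10 (not isolated), via cyclohexadienone 11 (not isolated)
Conditions: degassed p-xylene (0.02 M), 138 °C, Ar
Reagents that add atoms: none
Why: Heating opens the cyclobutenone by thermal conrotatory 4π electrocyclic ring opening to dienylketene 10, and the donor hydroxyl at C4 rotates outward so that the vinyl group ends up cis to the ketene. Thermal disrotatory 6π electrocyclization then joins the ketene carbon (C5′) to the vinyl terminus (C4′), closing ring B as cyclohexadienone 11, which tautomerizes to the hydroquinone. This is the Moore rearrangement of 4-alkenyl-4-hydroxycyclobutenones. No stereocentre is created, and the racemic carbinol centre of 9 is lost. The selectivity needed is outward rotation of the hydroxyl (inward rotation would let it trap the ketene as a butenolide), which the oxygen donor secures, while exclusion of air keeps the product at the hydroquinone level. The carbinol carbon becomes C2′ and the aryloxy carbon C1′, so the ether ends up beside a hydroxyl without any aryl C–O coupling.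

Step 7
Reactants: 12 2-(2-bromo-4-methoxyphenoxy)benzene-1,4-diol
Product: 13 2-(2-bromo-4-hydroxyphenoxy)benzene-1,4-diol
Conditions: BBr3 (4 equiv), CH2Cl2, −78 °C → rt; then H2O, 0 °C
Reagents that add atoms: none
Why: Lewis-acid ether cleavage with BBr3 removes the methyl group by bromide attack on the boron-complexed ether, leaving the diaryl ether and the aryl bromide untouched, the excess reagent allowing for the two free hydroxyls.

Step 8
Reactants: 13 2-(2-bromo-4-hydroxyphenoxy)benzene-1,4-diol
Product: 14 2,3,5-tribromo-6-(2,3,5-tribromo-4-hydroxyphenoxy)benzene-1,4-diol (target)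
Conditions: Br2 (5.2 equiv), AcOH, rt, dark; aq. Na2S2O4 wash
Reagents that add atoms: bromine, BrBr
Why: Electrophilic aromatic bromination should take the five positions ortho to a free hydroxyl (C3 and C5 of ring A; C3′, C4′ and C6′ of ring B), while C6–H of ring A, meta to its hydroxyl on a ring by then carrying three bromines, should be left alone at this stoichiometry.

**Compound list**

1 | diisopropyl squarate (3,4-diisopropoxycyclobut-3-ene-1,2-dione) | CC(C)OC1=C(OC(C)C)C(=O)C1=O | starting material
2 | 4-hydroxy-2,3-diisopropoxycyclobut-2-en-1-one (racemic) | CC(C)OC1=C(OC(C)C)C(O)C1=O | intermediate (not isolated)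
3 | 3-isopropoxycyclobut-3-ene-1,2-dione | CC(C)OC1=CC(=O)C1=O | intermediate
4 | 3-hydroxycyclobut-3-ene-1,2-dione (semisquaric acid) | OC1=CC(=O)C1=O | intermediate
5 | 3-chlorocyclobut-3-ene-1,2-dione (semisquaric chloride) | ClC1=CC(=O)C1=O | intermediate
6 | 2-bromo-4-methoxyphenol | COc1ccc(O)c(Br)c1 | starting material
7 | 3-(2-bromo-4-methoxyphenoxy)cyclobut-3-ene-1,2-dione | COc1ccc(OC2=CC(=O)C2=O)c(Br)c1 | intermediate
8 | vinylmagnesium bromide | C=C[Mg]Br | starting material
9 | 3-(2-bromo-4-methoxyphenoxy)-4-ethenyl-4-hydroxycyclobut-2-en-1-one (racemic) | C=CC1(O)C(Oc2ccc(OC)cc2Br)=CC1=O | intermediate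
10 | (3Z)-3-(2-bromo-4-methoxyphenoxy)-4-hydroxyhexa-1,3,5-trien-1-one | C=C/C(O)=C(\C=C=O)Oc1ccc(OC)cc1Br | intermediate (not isolated)
11 | 3-(2-bromo-4-methoxyphenoxy)-4-hydroxycyclohexa-2,4-dien-1-one | O=C1C=C(Oc2ccc(OC)cc2Br)C(O)=CC1 | intermediate (not isolated)
12 | 2-(2-bromo-4-methoxyphenoxy)benzene-1,4-diol | COc1ccc(Oc2cc(O)ccc2O)c(Br)c1 | intermediate
13 | 2-(2-bromo-4-hydroxyphenoxy)benzene-1,4-diol | Oc1ccc(Oc2cc(O)ccc2O)c(Br)c1 | intermediate
14 | 2,3,5-tribromo-6-(2,3,5-tribromo-4-hydroxyphenoxy)benzene-1,4-diol | Oc1c(Br)cc(Oc2c(O)c(Br)c(Br)c(O)c2Br)c(Br)c1Br | target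

**Count**

Total steps: 8. Longest linear sequence: 8 steps (1 → 14); compounds 6 and 8 are purchased.

**Steps most likely to fail, with fallbacks**

Step 4. The very electrophilic chloride, and the activated aryl ester once formed, may be hydrolysed or ring-opened by the base faster than O-acylation proceeds. The fallback sets out from 6 and avoids semisquaric acid and its chloride. Two equivalents of 6 are condensed with commercial 3,4-dichlorocyclobut-3-ene-1,2-dione (i-Pr2NEt, CH2Cl2, 0 °C) to give 3,4-bis(2-bromo-4-methoxyphenoxy)cyclobut-3-ene-1,2-dione F1. This diaryl squarate is reduced at one carbonyl with LiAlH(OtBu)3 in THF at −78 °C to 2,3-bis(2-bromo-4-methoxyphenoxy)-4-hydroxycyclobut-2-en-1-one F2. Catalytic HCl in CH2Cl2 should then transpose the hydroxyl and expel one equivalent of the phenol, exactly as in step 1. The route is rejoined at 7.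

Step 5. The vinyl nucleophile may add in a conjugate sense at the aryloxy carbon and expel the phenoxide, or the carbinol may collapse under acid during work-up. Addition to the wrong carbonyl is not a concern: after the same ring expansion it would still lead to 12, because the three remaining positions of ring B are all CH. The fallback sets out from 7 and uses a harder, strictly 1,2-selective alkynyl nucleophile. Ethynylmagnesium bromide (THF, −78 °C, neutral buffered quench) should give 3-(2-bromo-4-methoxyphenoxy)-4-ethynyl-4-hydroxycyclobut-2-en-1-one F3. Semihydrogenation at room temperature (H2, Pd/CaCO3 poisoned with Pb(OAc)2, quinoline, EtOAc) should then reduce only the terminal alkyne, sparing the aryl bromide and the ring alkene. The route is rejoined at 9.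

Step 8. Bromine may distribute unevenly over the two rings, leaving the hindered C6′ and C3 positions incomplete, or ring B may be oxidized to the quinone level, where the aryloxy group can be displaced. The fallback sets out from 12 and brominates the rings one after the other. With ring A still a deactivated bromoanisole, Br2 (3 equiv, AcOH, rt) should substitute only the hydroquinone ring, giving 2,3,5-tribromo-6-(2-bromo-4-methoxyphenoxy)benzene-1,4-diol F4. BBr3 in CH2Cl2 then frees the ring A phenol as 2,3,5-tribromo-6-(2-bromo-4-hydroxyphenoxy)benzene-1,4-diol F5. Br2 (2 equiv, AcOH, rt, Na2S2O4 wash) should finally fill the two positions ortho to that hydroxyl. The route is rejoined at 14.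

**Further compounds**

F1 | step 4 | 3,4-bis(2-bromo-4-methoxyphenoxy)cyclobut-3-ene-1,2-dione | COc1ccc(OC2=C(Oc3ccc(OC)cc3Br)C(=O)C2=O)c(Br)c1
F2 | step 4 | 2,3-bis(2-bromo-4-methoxyphenoxy)-4-hydroxycyclobut-2-en-1-one (racemic) | COc1ccc(OC2=C(Oc3ccc(OC)cc3Br)C(O)C2=O)c(Br)c1
F3 | step 5 | 3-(2-bromo-4-methoxyphenoxy)-4-ethynyl-4-hydroxycyclobut-2-en-1-one (racemic) | C#CC1(O)C(Oc2ccc(OC)cc2Br)=CC1=O
F4 | step 8 | 2,3,5-tribromo-6-(2-bromo-4-methoxyphenoxy)benzene-1,4-diol | COc1ccc(Oc2c(O)c(Br)c(Br)c(O)c2Br)c(Br)c1
F5 | step 8 | 2,3,5-tribromo-6-(2-bromo-4-hydroxyphenoxy)benzene-1,4-diol | Oc1ccc(Oc2c(O)c(Br)c(Br)c(O)c2Br)c(Br)c1
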